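## Retrosynthetic overview

- The δ‑lactone C–O bond is closed last, by acyl transfer from a C‑1 alkoxide that is created when alkenyl triflate 14 is coupled with aldehyde 20.
- Triflate 14 comes from ketone 11, which is assembled in one three‑component step (alkenyl 1,4‑addition, then enolate alkylation) on (R)‑6‑acetoxy‑2H‑pyran‑3(6H)‑one 3.
- Key disconnection: the anomeric C–O(acetyl) bond. Dynamic kinetic O‑acetylation of the Achmatowicz lactol 2 sets the absolute configuration; this acetate is the one found in the target, and it relays the C‑5 and C‑4a stereocentres.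
- Ring order: dihydropyran first (hemiacetal C–O closure from furfuryl alcohol), lactone last.
- Side fragments: alkenyl bromide 7 (Grignard + 2,3‑dibromopropene) and aldehyde 20 (isoprene monoxide + nitromethane, then Nef).

Assumption: catalyst enantiomers are written as those expected to give the stated configuration; if the sense of induction proves opposite, the mirror‑image catalyst (available in each case) is used.

## Route

Step 1
Reactants: 1 furfuryl alcohol
Product: 2 6-hydroxy-2H-pyran-3(6H)-one (racemic lactol)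
Conditions: NBS, NaHCO3, THF–H2O (4:1), 0 °C
Reagents that add atoms: water, O
Why: Achmatowicz oxidative ring expansion: bromonium oxidation of the furan, opening to the (Z)-keto-enal and hemiacetal C–O closure give the pyranone; the single stereocentre is formed racemic and configurationally labile.

Step 2
Reactants: 2 6-hydroxy-2H-pyran-3(6H)-one
Product: 3 (R)-6-acetoxy-2H-pyran-3(6H)-one
Conditions: Ac2O, (R)-benzotetramisole (5 mol %), i-Pr2NEt, CHCl3, −20 °C
Reagents that add atoms: acetic anhydride, CC(=O)OC(C)=O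
Why: Dynamic kinetic resolution by enantioselective acyl transfer (chiral isothiourea catalysis): the lactol enantiomers interconvert through the open-chain aldehyde and the chiral N-acetyl isothiouronium acetylates one hemiacetal enantiomer faster, which fixes the acetal stereocentre that is carried unchanged into the target.

Step 3
Reactants: 4 2-(2-bromoethyl)-2-methyl-1,3-dioxolane; 5 2,3-dibromopropene
Product: 7 2-(4-bromopent-4-en-1-yl)-2-methyl-1,3-dioxolane, via Grignard reagent 6 (not isolated)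
Conditions: Mg, THF, 30 °C; then 5, CuI (5 mol %), THF, −20 → 0 °C
Reagents that add atoms: none
Why: Copper-catalysed Grignard allylic substitution: the primary alkylmagnesium displaces the allylic bromide and leaves the vinylic bromide untouched; no stereocentre is formed.

Step 4
Reactants: 7 2-(4-bromopent-4-en-1-yl)-2-methyl-1,3-dioxolane; 3 (R)-6-acetoxy-2H-pyran-3(6H)-one; 8 methyl iodoacetate
Product: 11 methyl 2-[(2R,3R,4S)-2-acetoxy-3-[5-(2-methyl-1,3-dioxolan-2-yl)pent-1-en-2-yl]-5-oxotetrahydro-2H-pyran-4-yl]acetate, via alkenylmagnesium bromide 9 (not isolated), via bromomagnesium enolate 10 (not isolated)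
Conditions: 7, Mg, THF, 45 °C; add to 3, CuBr·SMe2 (10 mol %), THF, −78 °C; then HMPA, 8, −78 → −30 °C
Reagents that add atoms: none
Why: Copper-catalysed conjugate addition followed by enolate alkylation (three-component coupling): the alkenyl group adds to the enone β-carbon anti to the pseudo-axial anomeric acetate (sets C-3), and the regiodefined magnesium enolate is alkylated anti to the new C-3 branch (sets C-4).

Step 5
Reactants: 11 methyl 2-[(2R,3R,4S)-2-acetoxy-3-[5-(2-methyl-1,3-dioxolan-2-yl)pent-1-en-2-yl]-5-oxotetrahydro-2H-pyran-4-yl]acetate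
Product: 13 methyl 2-[(2R,3R,4S)-2-acetoxy-3-[5-(2-methyl-1,3-dioxolan-2-yl)pent-1-en-2-yl]-5-(trifluoromethylsulfonyloxy)-3,4-dihydro-2H-pyran-4-yl]acetate, via potassium enolate 12 (not isolated)
Conditions: KHMDS (1.1 equiv), THF, −78 °C, 20 min; then PhNTf2, −78 → −40 °C
Reagents that add atoms: N-phenyl-bis(trifluoromethanesulfonimide), O=S(=O)(N(c1ccccc1)S(=O)(=O)C(F)(F)F)C(F)(F)F
Why: Kinetic enolate O-triflation: the bulky amide base removes a proton from the unhindered O–CH2 (C-6) and not the tertiary, doubly branched C-4–H, so the enol ether C=C of the target is formed; the ketal keeps the side-chain ketone out of play and no stereocentre changes.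

Step 6
Reactants: 13 methyl 2-[(2R,3R,4S)-2-acetoxy-3-[5-(2-methyl-1,3-dioxolan-2-yl)pent-1-en-2-yl]-5-(trifluoromethylsulfonyloxy)-3,4-dihydro-2H-pyran-4-yl]acetate
Product: 14 methyl 2-[(2R,3R,4S)-2-acetoxy-3-(6-oxohept-1-en-2-yl)-5-(trifluoromethylsulfonyloxy)-3,4-dihydro-2H-pyran-4-yl]acetate
Conditions: PPTS (20 mol %), acetone–H2O (10:1), 45 °C
Reagents that add atoms: water, O
Why: Mild acid-catalysed ketal hydrolysis: the triflate-substituted enol ether is too electron-poor to protonate and the anomeric acetate, whose ring oxygen is tied up in that enol ether, does not ionise under these conditions.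

Step 7
Reactants: 15 2-methyl-2-vinyloxirane (racemic); 16 nitromethane
Product: 17 (E)-2-methyl-5-nitropent-2-en-1-ol
Conditions: Pd(PPh3)4 (2 mol %), MeNO2 (5 equiv), THF, rt; minor Z isomer removed by chromatography
Reagents that add atoms: none
Why: Tsuji–Trost alkylation under neutral conditions: Pd(0) opens the vinyl epoxide to an alkoxy π-allyl complex whose alkoxide deprotonates nitromethane, and the nitronate attacks the unsubstituted allyl terminus to give the (E)-1,4-adduct.

Step 8
Reactants: 17 (E)-2-methyl-5-nitropent-2-en-1-ol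
Product: 18 (E)-2-methyl-5-nitropent-2-en-1-yl acetate
Conditions: Ac2O, pyridine, DMAP (cat.), CH2Cl2, 0 °C
Reagents that add atoms: acetic anhydride, CC(=O)OC(C)=O
Why: Standard DMAP-catalysed O-acetylation of a primary allylic alcohol; the alkene geometry is untouched.

Step 9
Reactants: 18 (E)-2-methyl-5-nitropent-2-en-1-yl acetate
Product: 20 (E)-2-methyl-5-oxopent-2-en-1-yl acetate, via nitronate salt 19 (not isolated)
Conditions: DBU, THF, 0 °C; then 15% aq. TiCl3, NH4OAc (pH 5–6), 0 °C → rt; used at once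
Reagents that add atoms: water, O
Why: McMurry reductive Nef reaction: Ti(III) reduces the nitronate to the imine, which hydrolyses at buffered pH to the aldehyde without moving the β,γ-double bond into conjugation or cleaving the acetate.

Step 10
Reactants: 14 methyl 2-[(2R,3R,4S)-2-acetoxy-3-(6-oxohept-1-en-2-yl)-5-(trifluoromethylsulfonyloxy)-3,4-dihydro-2H-pyran-4-yl]acetate; 20 (E)-2-methyl-5-oxopent-2-en-1-yl acetate
Product: 22 (1S,4aS,5R,6R)-6-acetoxy-1-[(2E)-4-acetoxy-3-methylbut-2-en-1-yl]-5-(6-oxohept-1-en-2-yl)-4,4a,5,6-tetrahydro-1H-pyrano[3,4-c]pyran-3-one (CNP0120157.1), via hydroxy ester alkoxide 21 (not isolated)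
Conditions: CrCl2 (10 mol %), Kishi-type (R)-oxazoline–sulfonamide ligand (11 mol %), proton sponge (11 mol %), NiCl2·(2,9-dimethylphenanthroline) (2 mol %), Mn (2 equiv), Cp2ZrCl2 (1.2 equiv), LiCl (2 equiv), MeCN, rt; then 40 °C, 2 h
Reagents that add atoms: none
Why: Proposed new method: a ligand-controlled Ni/Cr alkenyl triflate–aldehyde coupling on a β-alkoxy cyclic enol triflate, a substrate class where it has not been shown, terminated by lactone C–O closure: Ni(0) inserts into the C–OTf bond, the alkenyl group passes to the chiral Cr(III) sulfonamide complex and adds to the aldehyde face selected by the ligand to give the (S)-alkoxide (sets C-1), Cp2ZrCl2 takes over the alkoxide to turn Cr over, and the zirconium alkoxide acylates the neighbouring methyl ester to form the lactone; the ring oxygen trans to the metal cannot β-eliminate because a cyclohexyne would result; the closest known chemistry is the catalytic asymmetric Nozaki–Hiyama–Kishi reaction and NHK/lactonisation cascades.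

## Compound list

1 | furfuryl alcohol | OCc1ccco1 | starting material
2 | 6-hydroxy-2H-pyran-3(6H)-one (racemic lactol) | OC1OCC(=O)C=C1 | intermediate
3 | (R)-6-acetoxy-2H-pyran-3(6H)-one | CC(=O)O[C@H]1OCC(=O)C=C1 | intermediate
4 | 2-(2-bromoethyl)-2-methyl-1,3-dioxolane | CC1(CCBr)OCCO1 | starting material
5 | 2,3-dibromopropene | C=C(Br)CBr | starting material
6 | [2-(2-methyl-1,3-dioxolan-2-yl)ethyl]magnesium bromide | CC1(CC[Mg]Br)OCCO1 | intermediate
7 | 2-(4-bromopent-4-en-1-yl)-2-methyl-1,3-dioxolane | C=C(Br)CCCC1(C)OCCO1 | intermediate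
8 | methyl iodoacetate | COC(=O)CI | starting material
9 | [5-(2-methyl-1,3-dioxolan-2-yl)pent-1-en-2-yl]magnesium bromide | C=C([Mg]Br)CCCC1(C)OCCO1 | intermediate
10 | bromomagnesium enolate of the (2R,3R)-2-acetoxy-3-alkenyl-tetrahydropyran-5-one (C4=C5 enolate) | C=C(CCCC2(C)OCCO2)[C@@H]1[C@@H](OC(C)=O)OCC(O[Mg]Br)=C1 | intermediate
11 | methyl 2-[(2R,3R,4S)-2-acetoxy-3-[5-(2-methyl-1,3-dioxolan-2-yl)pent-1-en-2-yl]-5-oxotetrahydro-2H-pyran-4-yl]acetate | C=C(CCCC2(C)OCCO2)[C@@H]1[C@@H](OC(C)=O)OCC(=O)[C@H]1CC(=O)OC | intermediate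
12 | potassium enolate of 11 (C5=C6 enolate) | [K+].C=C(CCCC2(C)OCCO2)[C@@H]1[C@@H](OC(C)=O)OC=C([O-])[C@H]1CC(=O)OC | intermediate
13 | methyl 2-[(2R,3R,4S)-2-acetoxy-3-[5-(2-methyl-1,3-dioxolan-2-yl)pent-1-en-2-yl]-5-(trifluoromethylsulfonyloxy)-3,4-dihydro-2H-pyran-4-yl]acetate | C=C(CCCC2(C)OCCO2)[C@@H]1[C@@H](OC(C)=O)OC=C(OS(=O)(=O)C(F)(F)F)[C@H]1CC(=O)OC | intermediate
14 | methyl 2-[(2R,3R,4S)-2-acetoxy-3-(6-oxohept-1-en-2-yl)-5-(trifluoromethylsulfonyloxy)-3,4-dihydro-2H-pyran-4-yl]acetate | C=C(CCCC(C)=O)[C@@H]1[C@@H](OC(C)=O)OC=C(OS(=O)(=O)C(F)(F)F)[C@H]1CC(=O)OC | intermediate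
15 | 2-methyl-2-vinyloxirane (isoprene monoxide, racemic) | C=CC1(C)CO1 | starting material
16 | nitromethane | C[N+](=O)[O-] | starting material
17 | (E)-2-methyl-5-nitropent-2-en-1-ol | [O-][N+](=O)CC/C=C(\C)CO | intermediate
18 | (E)-2-methyl-5-nitropent-2-en-1-yl acetate | [O-][N+](=O)CC/C=C(\C)COC(C)=O | intermediate
19 | DBU-H+ nitronate of 18 | [O-][N+]([O-])=CC/C=C(\C)COC(C)=O.C1CCC2=[NH+]CCCN2CC1 | intermediate
20 | (E)-2-methyl-5-oxopent-2-en-1-yl acetate | O=CC/C=C(\C)COC(C)=O | intermediate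
21 | methyl 2-[(2R,3R,4S)-2-acetoxy-5-[(1S,3E)-5-acetoxy-1-hydroxy-4-methylpent-3-en-1-yl]-3-(6-oxohept-1-en-2-yl)-3,4-dihydro-2H-pyran-4-yl]acetate (present as its Cr/Zr alkoxide) | C=C(CCCC(C)=O)[C@@H]1[C@@H](OC(C)=O)OC=C([C@@H](O)C/C=C(\C)COC(C)=O)[C@H]1CC(=O)OC | intermediate
22 | (1S,4aS,5R,6R)-6-acetoxy-1-[(2E)-4-acetoxy-3-methylbut-2-en-1-yl]-5-(6-oxohept-1-en-2-yl)-4,4a,5,6-tetrahydro-1H-pyrano[3,4-c]pyran-3-one (CNP0120157.1) | C=C(CCCC(C)=O)[C@@H]1[C@@H](OC(C)=O)OC=C2[C@H](C/C=C(\C)COC(C)=O)OC(=O)C[C@H]21 | target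

## Step count and risk

Total steps: 10. Longest linear sequence: 6 (steps 1, 2, 4, 5, 6, 10, from furfuryl alcohol).

The three steps most likely to fail:

Step 4. The enone carries a γ-acyloxy (anomeric acetate) group, which organocopper reagents can cleave reductively or ionise; the Grignard may also enolise C-2, and magnesium enolates alkylate sluggishly. The fallback sets out from 7 and 3 and comes back at 11. Bromide 7 is converted by Miyaura borylation (B2pin2, PdCl2(PPh3)2, KOPh, toluene, 50 °C) into 4,4,5,5-tetramethyl-2-[5-(2-methyl-1,3-dioxolan-2-yl)pent-1-en-2-yl]-1,3,2-dioxaborolane F1. A neutral rhodium-catalysed Hayashi–Miyaura 1,4-addition of this boronate to 3 ([Rh(cod)OH]2, dioxane–H2O, rt) avoids electron transfer and gives, anti to the acetate, (2R,3R)-3-[5-(2-methyl-1,3-dioxolan-2-yl)pent-1-en-2-yl]-5-oxotetrahydro-2H-pyran-2-yl acetate F2. Kinetic enolisation of this ketone on the side away from the ring oxygen (LiHMDS, THF, −78 °C) and alkylation with 8 anti to the C-3 branch returns to 11.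

Step 5. α-Alkoxy ketones are normally deprotonated on the side away from oxygen, so enolisation at C-6 relies on the steric shielding of the tertiary C-4–H and may give the wrong enol triflate. The fallback sets out from 11 and comes back at 13. Soft enolisation (TMSOTf, Et3N, CH2Cl2, −78 → 0 °C), which favours the oxygen-substituted, less hindered enol, gives methyl 2-[(2R,3R,4S)-2-acetoxy-3-[5-(2-methyl-1,3-dioxolan-2-yl)pent-1-en-2-yl]-5-(trimethylsilyloxy)-3,4-dihydro-2H-pyran-4-yl]acetate F3. This isolable silyl enol ether is purified and converted regiospecifically into the triflate with CsF and PhNTf2 in DME at rt, which gives 13.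

Step 10 (the proposed new step). The chiral Cr catalyst may not control the new carbinol centre on this untested enol-ether triflate, the β,γ-unsaturated aldehyde may isomerise, and the zirconium alkoxide may not lactonise. The fallback uses known chemistry, sets out from 14 and 20 and comes back at 21 and then 22. A stoichiometric Nozaki–Hiyama–Kishi coupling (CrCl2 4 equiv, NiCl2 1 mol %, DMSO, rt) gives methyl 2-[(2R,3R,4S)-2-acetoxy-5-[(3E)-5-acetoxy-1-hydroxy-4-methylpent-3-en-1-yl]-3-(6-oxohept-1-en-2-yl)-3,4-dihydro-2H-pyran-4-yl]acetate as a mixture of carbinol epimers F4. Dess–Martin oxidation (NaHCO3, CH2Cl2, 0 °C) gives methyl 2-[(2R,3R,4S)-2-acetoxy-5-[(3E)-5-acetoxy-4-methylpent-3-enoyl]-3-(6-oxohept-1-en-2-yl)-3,4-dihydro-2H-pyran-4-yl]acetate F5. Corey–Bakshi–Shibata reduction of this enone (Me-CBS oxazaborolidine, catecholborane, toluene, −78 °C) gives the (S)-alcohol 21 as the free hydroxy ester, and DMAP (cat.) in toluene at 50 °C closes the lactone to 22.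

## Further compounds

F1 | step 4 | 4,4,5,5-tetramethyl-2-[5-(2-methyl-1,3-dioxolan-2-yl)pent-1-en-2-yl]-1,3,2-dioxaborolane | C=C(CCCC1(C)OCCO1)B1OC(C)(C)C(C)(C)O1
F2 | step 4 | (2R,3R)-3-[5-(2-methyl-1,3-dioxolan-2-yl)pent-1-en-2-yl]-5-oxotetrahydro-2H-pyran-2-yl acetate | C=C(CCCC2(C)OCCO2)[C@@H]1[C@@H](OC(C)=O)OCC(=O)C1
F3 | step 5 | methyl 2-[(2R,3R,4S)-2-acetoxy-3-[5-(2-methyl-1,3-dioxolan-2-yl)pent-1-en-2-yl]-5-(trimethylsilyloxy)-3,4-dihydro-2H-pyran-4-yl]acetate | C=C(CCCC2(C)OCCO2)[C@@H]1[C@@H](OC(C)=O)OC=C(O[Si](C)(C)C)[C@H]1CC(=O)OC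
F4 | step 10 | methyl 2-[(2R,3R,4S)-2-acetoxy-5-[(3E)-5-acetoxy-1-hydroxy-4-methylpent-3-en-1-yl]-3-(6-oxohept-1-en-2-yl)-3,4-dihydro-2H-pyran-4-yl]acetate (carbinol epimers) | C=C(CCCC(C)=O)[C@@H]1[C@@H](OC(C)=O)OC=C(C(O)C/C=C(\C)COC(C)=O)[C@H]1CC(=O)OC
F5 | step 10 | methyl 2-[(2R,3R,4S)-2-acetoxy-5-[(3E)-5-acetoxy-4-methylpent-3-enoyl]-3-(6-oxohept-1-en-2-yl)-3,4-dihydro-2H-pyran-4-yl]acetate | C=C(CCCC(C)=O)[C@@H]1[C@@H](OC(C)=O)OC=C(C(=O)C/C=C(\C)COC(C)=O)[C@H]1CC(=O)OC
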